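The six O‑alkyl bonds are cut first. The pyranone of the 6‑linked unit is then cut at O1–C2/C2–C3 (a one‑carbon unit) and at C4–C4a (an arylacetyl unit). This leaves an 8'‑aryl isoflavone; primed locants refer to the 8‑linked unit.
The enabling feature is ring A of the 6‑linked unit. C6, bonded to C8', sits between the oxygenated C5 and C7, and O1 on C8a lies para to C6. This is a 2‑aryl‑3,5‑dialkoxyphenol, the pattern a cyclobutenone/ynol ether benzannulation delivers, and each oxygen arrives with its own tag (OH, OEt, OBn).
Ring A is cut at C6–C7 and C4a–C5 into an 8‑(ethoxyethynyl)isoflavone and 3‑(benzyloxy)cyclobutenone. The first comes from iodinated tri‑O‑methylgenistein and ethoxyacetylene, the second from ketene, ethoxyacetylene and benzyl alcohol.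
In the forward direction the 8‑linked unit is bought with all three rings. Ring A of the second unit is grown on C8'. Ring C then closes onto the debenzylated para oxygen, and ring B enters with the arylacetic acid.
There are no stereocentres. The only stereogenic element is the C6–C8' axis, which forms without control.

Key step: step 6

Assumption: the target is drawn without a descriptor for the C6–C8' axis, so it is made as the racemate, and every intermediate with a stereogenic axis is racemic as well.

Step 1
Reactants: 1 genistein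
Product: 2 5,7-dimethoxy-3-(4-methoxyphenyl)chromen-4-one (tri-O-methylgenistein)
Conditions: Me2SO4 (6 equiv), K2CO3, acetone, reflux
Reagents that add atoms: dimethyl sulfate, COS(=O)(=O)OC
Why: Exhaustive Williamson O-methylation, in which an excess of dimethyl sulfate with K2CO3 in boiling acetone should alkylate even the hydrogen-bonded 5-OH while the weak base leaves the pyranone ring closed.

Step 2
Reactants: 2 tri-O-methylgenistein
Product: 3 8-iodo-5,7-dimethoxy-3-(4-methoxyphenyl)chromen-4-one
Conditions: NIS (1.05 equiv), TFA (cat.), MeCN, 0 °C → rt, dark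
Reagents that add atoms: N-iodosuccinimide, O=C1CCC(=O)N1I
Why: Electrophilic aromatic iodination, which in fully O-alkylated 5,7-dioxygenated chromones goes to C8 (ortho to the 7-methoxy group and O1, para to the 5-methoxy group) because C6 is wedged between two methoxy groups and the anisyl ring is less activated, so that one equivalent of NIS should give the 8-iodide.

Step 3
Reactants: 3 8-iodo-5,7-dimethoxy-3-(4-methoxyphenyl)chromen-4-one; 4 ethoxyacetylene
Product: 7 8-(ethoxyethynyl)-5,7-dimethoxy-3-(4-methoxyphenyl)chromen-4-one, via lithium ethoxyacetylide 5 (not isolated), via ethoxyethynylzinc chloride 6 (not isolated)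
Conditions: 4 (2 equiv), n-BuLi, THF, −78 °C; ZnCl2, −78 → 0 °C; 3, Pd(PPh3)4 (5 mol %), THF, rt → 45 °C; chromatography on Et3N-deactivated silica
Reagents that add atoms: n-butyllithium, CCCC[Li] (lithium of 5 only); zinc dichloride, Cl[Zn]Cl (zinc and chlorine of 6 only)
Why: Negishi coupling of an alkoxyethynylzinc chloride with an aryl iodide, preferred to a copper/amine alkynylation because the acid- and nucleophile-sensitive ynol ether is formed under neutral conditions, the slim alkynylzinc reaches the doubly ortho-flanked C8–Pd bond, and the organozinc does not add to the chromone.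

Step 4
Reactants: 8 acetone; 4 ethoxyacetylene
Product: 10 3-ethoxycyclobut-2-en-1-one, via ketene 9 (not isolated)
Conditions: 8, hot-wire ketene generator (ca. 700 °C); gas stream into 4, CH2Cl2, 0 °C → rt
Reagents that add atoms: none
Why: Thermal [2+2] cycloaddition of ketene to an ynol ether, in which the nucleophilic terminal alkyne carbon attacks the ketene carbonyl carbon so that the ethoxy group ends up at C3, the classical entry to this cyclobutenone.

Step 5
Reactants: 10 3-ethoxycyclobut-2-en-1-one; 11 benzyl alcohol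
Product: 12 3-(benzyloxy)cyclobut-2-en-1-one
Conditions: 11 (3 equiv), camphorsulfonic acid (5 mol %), 5 Å MS, toluene, 35 °C
Reagents that add atoms: none
Why: Acid-catalysed transetherification of a vinylogous ester by addition–elimination at C3, the pathway by which this enol ether is also hydrolysed, pulled forward by uptake of ethanol in the sieves and run far below the temperature at which the four-membered ring opens.

Step 6
Reactants: 7 8-(ethoxyethynyl)-5,7-dimethoxy-3-(4-methoxyphenyl)chromen-4-one; 12 3-(benzyloxy)cyclobut-2-en-1-one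
Product: 17 8-[4-(benzyloxy)-2-ethoxy-6-hydroxyphenyl]-5,7-dimethoxy-3-(4-methoxyphenyl)chromen-4-one, via vinylketene 13 (not isolated), via vinylcyclobutenone 14 (not isolated), via dienylketene 15 (not isolated), via cyclohexadienone 16 (not isolated)
Conditions: 12 (2.5 equiv), toluene (0.4 M), sealed tube, 85 °C, then 115 °C; K2CO3, MeOH, rt (releases any phenol O-acylated by surplus ketene)
Reagents that add atoms: none
Why: Heat opens 12 by 4π electrocyclic cleavage of its C1–C4 bond to the vinylketene 13, whose ketene C=C adds [2+2] to the triple bond of 7 to give 14, and a second 4π opening turns 14 into the dienylketene 15. The only ring formed, benzene ring A, closes by thermal 6π electrocyclization of 15 between the ketene carbon and the CH2 terminus, and enolization of dienone 16 makes the sequence irreversible; in sum the alkyne is inserted into the C1–C2 bond of 12, which creates C6–C7 and C4a–C5 of the target. This is the Danheiser benzannulation of a cyclobutenone with an alkoxyalkyne, the established route to 2-substituted resorcinol monoethers, used here with an oxygen at C3 of the cyclobutenone so that a phloroglucinol results. The selectivity needed is regiochemical: the oxygen lone pair of the ynol ether makes the aryl-bearing alkyne carbon the nucleophile, it bonds to the electrophilic ketene carbonyl carbon, and OH and OEt therefore end up on either side of the biaryl bond with OBn para to it. No stereocentre survives (C4 of 14 is lost on ring opening) and the hindered biaryl axis forms as a racemate. The first stage is held at 85 °C, below the range in which ethyl ynol ethers lose ethylene by a retro-ene reaction, 12 is taken in excess because 13 also oligomerizes, and the electron-poor C2'=C3' bond of the chromone is no ketenophile.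

Step 7
Reactants: 17 8-[4-(benzyloxy)-2-ethoxy-6-hydroxyphenyl]-5,7-dimethoxy-3-(4-methoxyphenyl)chromen-4-one
Product: 18 8-[4-(benzyloxy)-2,6-diethoxyphenyl]-5,7-dimethoxy-3-(4-methoxyphenyl)chromen-4-one
Conditions: EtI, K2CO3, DMF, 50 °C
Reagents that add atoms: iodoethane, CCI
Why: Williamson etherification, with ethyl chosen on purpose because two identical flanking ethoxy groups make the two remaining CH positions of ring A equivalent, so that the later acylation can give only one constitution.

Step 8
Reactants: 18 8-[4-(benzyloxy)-2,6-diethoxyphenyl]-5,7-dimethoxy-3-(4-methoxyphenyl)chromen-4-one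
Product: 19 8-(2,6-diethoxy-4-hydroxyphenyl)-5,7-dimethoxy-3-(4-methoxyphenyl)chromen-4-one
Conditions: H2 (1 atm), 10% Pd/C, EtOAc–THF, rt, stopped after one equivalent of H2
Reagents that add atoms: none
Why: Catalytic hydrogenolysis of a benzyl aryl ether, which at one atmosphere in an aprotic medium should outpace saturation of the C2'=C3' bond and, unlike a boron trihalide, spares the 5'-methoxy group next to the carbonyl, so that only the oxygen para to the biaryl bond is set free.

Step 9
Reactants: 19 8-(2,6-diethoxy-4-hydroxyphenyl)-5,7-dimethoxy-3-(4-methoxyphenyl)chromen-4-one; 20 4-methoxyphenylacetic acid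
Product: 21 8-{2,6-diethoxy-4-hydroxy-3-[(4-methoxyphenyl)acetyl]phenyl}-5,7-dimethoxy-3-(4-methoxyphenyl)chromen-4-one
Conditions: 20 (1.5 equiv), BF3·OEt2 (solvent), 80 °C; aq NaOAc
Reagents that add atoms: none
Why: Friedel–Crafts C-acylation of a phenol with an arylacetic acid in BF3·OEt2, the standard deoxybenzoin synthesis of isoflavone chemistry, directed to the phloroglucinol-type ring A as the most electron-rich arene (C6' belongs to a BF3-complexed chromone, the anisyl rings carry one donor only) and there to either of two equivalent positions ortho to the free OH, which chelates the new ketone.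

Step 10
Reactants: 21 8-{2,6-diethoxy-4-hydroxy-3-[(4-methoxyphenyl)acetyl]phenyl}-5,7-dimethoxy-3-(4-methoxyphenyl)chromen-4-one
Product: 23 5,7-diethoxy-5',7'-dimethoxy-3,3'-bis(4-methoxyphenyl)-[6,8'-bichromene]-4,4'-dione, via enaminone 22 (not isolated)
Conditions: Me2NCH(OMe)2 (4 equiv), toluene, 95 °C
Reagents that add atoms: N,N-dimethylformamide dimethyl acetal, COC(OC)N(C)C
Why: Isoflavone ring closure of a 2-hydroxydeoxybenzoin with a formamide acetal: condensation at the doubly activated CH2 gives enaminone 22, whose only free hydroxyl adds to the β-carbon (6-endo-trig) and expels dimethylamine, and because the C5 and C7 oxygens are ethers the pyranone can close only onto the oxygen para to the biaryl bond, which fixes the 6-linkage.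

Step 11
Reactants: 23 5,7-diethoxy-5',7'-dimethoxy-3,3'-bis(4-methoxyphenyl)-[6,8'-bichromene]-4,4'-dione
Product: 24 5,5',7,7'-tetrahydroxy-3,3'-bis(4-hydroxyphenyl)-[6,8'-bichromene]-4,4'-dione (6,8'-bigenistein, CNP0184660.0)
Conditions: BBr3 (20 equiv), CH2Cl2, −78 °C → rt; ice–water
Reagents that add atoms: none
Why: Global cleavage of aryl alkyl ethers with BBr3, routine for permethylated isoflavones and biflavonoids and equally valid for ethyl ethers, run cold and aprotic so that no Wessely–Moser type opening and reclosure of a 5-hydroxychromone can exchange 6- and 8-linkages.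

Compound list
1 | genistein | O=c1c(-c2ccc(O)cc2)coc2cc(O)cc(O)c12 | starting material
2 | 5,7-dimethoxy-3-(4-methoxyphenyl)chromen-4-one | COc1cc(OC)c2c(c1)occ(-c1ccc(OC)cc1)c2=O | intermediate
3 | 8-iodo-5,7-dimethoxy-3-(4-methoxyphenyl)chromen-4-one | COc1cc(OC)c2c(c1I)occ(-c1ccc(OC)cc1)c2=O | intermediate
4 | ethoxyacetylene | CCOC#C | starting material
5 | lithium ethoxyacetylide | CCOC#C[Li] | intermediate
6 | (ethoxyethynyl)zinc chloride | CCOC#C[Zn]Cl | intermediate
7 | 8-(ethoxyethynyl)-5,7-dimethoxy-3-(4-methoxyphenyl)chromen-4-one | CCOC#Cc1c(OC)cc(OC)c2c1occ(-c1ccc(OC)cc1)c2=O | intermediate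
8 | acetone | CC(C)=O | starting material
9 | ketene | C=C=O | intermediate
10 | 3-ethoxycyclobut-2-en-1-one | CCOC1=CC(=O)C1 | intermediate
11 | benzyl alcohol | OCc1ccccc1 | starting material
12 | 3-(benzyloxy)cyclobut-2-en-1-one | O=C1CC(OCc2ccccc2)=C1 | intermediate
13 | 3-(benzyloxy)buta-1,3-dien-1-one (vinylketene) | O=C=CC(=C)OCc1ccccc1 | intermediate
14 | 8-{4-[1-(benzyloxy)ethenyl]-3-ethoxy-1-oxocyclobut-2-en-2-yl}-5,7-dimethoxy-3-(4-methoxyphenyl)chromen-4-one (racemic) | CCOC1=C(C(=O)C1C(=C)OCc1ccccc1)c1c(OC)cc(OC)c2c1occ(-c1ccc(OC)cc1)c2=O | intermediate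
15 | 8-[5-(benzyloxy)-3-ethoxy-1-oxohexa-1,3,5-trien-2-yl]-5,7-dimethoxy-3-(4-methoxyphenyl)chromen-4-one (dienylketene, ketenyl and vinyl groups cis on the central double bond) | CCO/C(=C/C(=C)OCc1ccccc1)C(=C=O)c1c(OC)cc(OC)c2c1occ(-c1ccc(OC)cc1)c2=O | intermediate
16 | 8-[4-(benzyloxy)-2-ethoxy-6-oxocyclohexa-1,3-dien-1-yl]-5,7-dimethoxy-3-(4-methoxyphenyl)chromen-4-one | CCOC1=C(C(=O)CC(OCc2ccccc2)=C1)c1c(OC)cc(OC)c2c1occ(-c1ccc(OC)cc1)c2=O | intermediate
17 | 8-[4-(benzyloxy)-2-ethoxy-6-hydroxyphenyl]-5,7-dimethoxy-3-(4-methoxyphenyl)chromen-4-one | CCOc1cc(OCc2ccccc2)cc(O)c1-c1c(OC)cc(OC)c2c1occ(-c1ccc(OC)cc1)c2=O | intermediate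
18 | 8-[4-(benzyloxy)-2,6-diethoxyphenyl]-5,7-dimethoxy-3-(4-methoxyphenyl)chromen-4-one | CCOc1cc(OCc2ccccc2)cc(OCC)c1-c1c(OC)cc(OC)c2c1occ(-c1ccc(OC)cc1)c2=O | intermediate
19 | 8-(2,6-diethoxy-4-hydroxyphenyl)-5,7-dimethoxy-3-(4-methoxyphenyl)chromen-4-one | CCOc1cc(O)cc(OCC)c1-c1c(OC)cc(OC)c2c1occ(-c1ccc(OC)cc1)c2=O | intermediate
20 | 4-methoxyphenylacetic acid | COc1ccc(CC(=O)O)cc1 | starting material
21 | 8-{2,6-diethoxy-4-hydroxy-3-[(4-methoxyphenyl)acetyl]phenyl}-5,7-dimethoxy-3-(4-methoxyphenyl)chromen-4-one | CCOc1cc(O)c(C(=O)Cc2ccc(OC)cc2)c(OCC)c1-c1c(OC)cc(OC)c2c1occ(-c1ccc(OC)cc1)c2=O | intermediate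
22 | 8-{3-[3-(dimethylamino)-2-(4-methoxyphenyl)prop-2-enoyl]-2,6-diethoxy-4-hydroxyphenyl}-5,7-dimethoxy-3-(4-methoxyphenyl)chromen-4-one (enaminone) | CCOc1cc(O)c(C(=O)C(=CN(C)C)c2ccc(OC)cc2)c(OCC)c1-c1c(OC)cc(OC)c2c1occ(-c1ccc(OC)cc1)c2=O | intermediate
23 | 5,7-diethoxy-5',7'-dimethoxy-3,3'-bis(4-methoxyphenyl)-[6,8'-bichromene]-4,4'-dione | CCOc1cc2occ(-c3ccc(OC)cc3)c(=O)c2c(OCC)c1-c1c(OC)cc(OC)c2c1occ(-c1ccc(OC)cc1)c2=O | intermediate
24 | 5,5',7,7'-tetrahydroxy-3,3'-bis(4-hydroxyphenyl)-[6,8'-bichromene]-4,4'-dione | O=c1c(-c2ccc(O)cc2)coc2cc(O)c(-c3c(O)cc(O)c4c(=O)c(-c5ccc(O)cc5)coc34)c(O)c12 | target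

Total step count: 11. Longest linear sequence: 9 steps (1, 2, 3, 6, 7, 8, 9, 10, 11). Steps 4 and 5 form the side branch.

Steps most likely to fail

Step 6. The cyclobutenone is a vinylogous ester and may open only at temperatures the ethyl ynol ether does not tolerate. Retro-ene loss of ethylene, oligomerization of the vinylketene, or a stalled [2+2] addition at the doubly ortho-flanked alkyne carbon could then consume the material.
The fallback sets out from 3 and comes back at 18. It makes the tagged ring A separately and forges the biaryl bond by cross-coupling.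
- Purchased 2-bromoresorcinol is ethylated twice (EtI, K2CO3, DMF) to 2-bromo-1,3-diethoxybenzene F1.
- C–H borylation ([Ir(OMe)(cod)]2, 4,4'-di-tert-butyl-2,2'-bipyridine, B2pin2, THF, 80 °C) strikes the only CH without an ortho neighbour and gives 2-(4-bromo-3,5-diethoxyphenyl)-4,4,5,5-tetramethyl-1,3,2-dioxaborolane F2.
- Oxidation (H2O2, NaOH, THF, 0 °C) gives 4-bromo-3,5-diethoxyphenol F3.
- Benzylation (BnBr, K2CO3, DMF) gives 5-(benzyloxy)-2-bromo-1,3-diethoxybenzene F4.
- Bromine–lithium exchange (n-BuLi, THF, −78 °C) gives [4-(benzyloxy)-2,6-diethoxyphenyl]lithium F5.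
- Quenching with B(OMe)3 and dilute HCl gives [4-(benzyloxy)-2,6-diethoxyphenyl]boronic acid F6.
- Suzuki–Miyaura coupling of the boronic acid with 3 (Pd(OAc)2, SPhos, K3PO4, toluene–H2O, 90 °C) delivers 18.

Step 9. Hot BF3·OEt2 may strip the ethyl group next to the new ketone, which would open the way to ring closure onto the wrong oxygen. It may also cleave the 5'-methyl group, or the reaction may stop at O-acylation because the C-position between OH and OEt is crowded.
The fallback sets out from 19 and comes back at 21. It uses a nitrile as the electrophile at low temperature in a Houben–Hoesch reaction. 4-Methoxyphenylacetonitrile, ZnCl2 and HCl gas in Et2O at 0 °C precipitate the hydrochloride of 8-{2,6-diethoxy-4-hydroxy-3-[2-(4-methoxyphenyl)ethanimidoyl]phenyl}-5,7-dimethoxy-3-(4-methoxyphenyl)chromen-4-one F7. Warm water hydrolyses this to 21.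

Step 5. Attack of the alcohol at the strained carbonyl with retro-Claisen ring cleavage, adventitious hydrolysis, or an unfavourable exchange equilibrium may outrun the clean swap of ethoxy for benzyloxy.
The fallback sets out from 10 and comes back at 12. It replaces the equilibrium by hydrolysis and irreversible O-alkylation. Cold dilute HCl converts 10 into cyclobutane-1,3-dione, present as its enol 3-hydroxycyclobut-2-en-1-one F8. This acidic enol is O-benzylated with 11 under Mitsunobu conditions (PPh3, diisopropyl azodicarboxylate, THF, 0 °C) to give 12.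

Further compounds
F1 | step 6 | 2-bromo-1,3-diethoxybenzene | CCOc1cccc(OCC)c1Br
F2 | step 6 | 2-(4-bromo-3,5-diethoxyphenyl)-4,4,5,5-tetramethyl-1,3,2-dioxaborolane | CCOc1cc(cc(OCC)c1Br)B1OC(C)(C)C(C)(C)O1
F3 | step 6 | 4-bromo-3,5-diethoxyphenol | CCOc1cc(O)cc(OCC)c1Br
F4 | step 6 | 5-(benzyloxy)-2-bromo-1,3-diethoxybenzene | CCOc1cc(OCc2ccccc2)cc(OCC)c1Br
F5 | step 6 | [4-(benzyloxy)-2,6-diethoxyphenyl]lithium | CCOc1cc(OCc2ccccc2)cc(OCC)c1[Li]
F6 | step 6 | [4-(benzyloxy)-2,6-diethoxyphenyl]boronic acid | CCOc1cc(OCc2ccccc2)cc(OCC)c1B(O)O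
F7 | step 9 | 8-{2,6-diethoxy-4-hydroxy-3-[2-(4-methoxyphenyl)ethanimidoyl]phenyl}-5,7-dimethoxy-3-(4-methoxyphenyl)chromen-4-one | CCOc1cc(O)c(C(=N)Cc2ccc(OC)cc2)c(OCC)c1-c1c(OC)cc(OC)c2c1occ(-c1ccc(OC)cc1)c2=O
F8 | step 5 | 3-hydroxycyclobut-2-en-1-one | O=C1CC(O)=C1
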